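Carbon labels C1–C20 follow the gibberellane numbering of the target and denote the same atoms in every intermediate. C10 is the spiro carbon, C20 the lactone carbonyl, and C9–C11–C12 the three-carbon unit of the lactone ring.

## Analysis of the target

The target is pentacyclic: ring A (C1–C5, C10), ring B (C5, C6, C8, C9, C10), ring C (C8, C9, C11–C14), ring D (C8, C13–C16) and a δ-lactone from C20 to the C12 oxygen. It has ten stereocentres (C2, C3, C4, C5, C6, C8, C9, C10, C12, C13). Rings A and B are trans-fused, rings B and C cis-fused. C19, C20 and the C5–C6 bond lie on one face of ring A; the 2,3-diol, the C4 methyl group and C9 lie on the other. Sensitive groups are the exocyclic C16=C17 alkene, the cis-diol, two hindered carboxylic acids (C7, C19) and the lactone. The difficulty is the density: two quaternary carbons (C4, C10) flank C5, a third (C8) is a bridgehead, and the lactone must span ring C 1,3-diaxially. The strategy rests on one feature: C8, C9, C11, C12, C13, C16 and C15 form a cycloheptane bridged by C14, and the lactone joins C9 and C12, the two ends of the three-carbon unit C9–C11–C12. That seven-membered ring is therefore the sum of a five-carbon cyclopentadiene (C8, C15, C16, C13 with C14 as its CH2) and a three-carbon oxyallyl unit that already lies inside the lactone.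

## Retrosynthetic reasoning

**39 back to 37.** The two acids and the diol are unmasked last, from diol diester 38 and acetonide diester 37. Only O–CH3 and acetal C–O bonds are cut; the free acids and diol would interfere with every earlier organometallic or basic step.

**37 back to 33.** The C16=C17 bond is cut to ketone 36, which comes from alcohol 35 and alkene 33 by hydroboration. The cycloaddition leaves its alkene at C15=C16, and quaternary C8 should direct boron to C16.

**33 back to 30.** The C11 carbonyl of ketone 30 is removed by way of alcohol 31 and thionocarbonate 32. The oxygen is only needed to generate the cation; no carbon–carbon bond is involved.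

**30 back to 28.** C8–C9 and C12–C13 are cut together, through oxyallyl cation 29. These are the two bonds that close the seven-membered ring; cutting them also opens rings B and C and removes four stereocentres, leaving chloro ketone 28 with a tethered cyclopentadienyl ring. The forward reaction must ionise C9–Cl, bond both cation termini to the diene termini on one face, and do so in the arrangement that puts the lactone on the C14 side.

**28 back to 22.** The cyclopentadienyl ring and the C7 ester are traced to the allylic bicyclic lactone in 26, which is opened by palladium through acid 27. The diene is too sensitive to carry, so it stays masked until the step before the cycloaddition. The lactone ring of 26 is cut at C12–O and C11–C12 to diazoketone 25, mixed anhydride 24 and acid 23, itself from silylethyl ester 22. The neighbouring tert-butyl ester supplies the ring oxygen, so C20 needs no separate deprotection.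

**22 back to 17.** The alkene of the bicyclic lactone comes from bromide 21 by elimination. The acetonide and diol (21, 20) come from alkene 19, made from ketone 17 through enol triflate 18. The bromide keeps the five-membered ring saturated while the ring A alkene is dihydroxylated.

**17 back to 12 and 14.** C5–C6 and C4–CH3 are cut in one operation, through enolates 15 and 16. The lactone enolate brings C6, C7 and the future diene as one rigid chiral unit; the alkylidene keto ester 12 accepts it at C5 and is then methylated at C4. Both new ring stereocentres are set relative to C10.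

**12 back to 4 and 3.** The methyl ester on C4 comes from iodide 11, and the enone from alkene 9 by allylic oxidation (10). The chlorine on C9 is placed in 7 (enolate 8), the only stage at which C9 is the sole enolisable carbon. Alkene 7 comes from ketone 5 through triflate 6. C10 is set in 5 by asymmetric alkylation of keto ester 4 with bromoacetate 3, made from 1 and 2.

**14 back to 13.** Bromolactone 14 comes from acid 13 in one step; the single stereocentre of 13 fixes all three of 14.

## Alternatives that were turned down

**Alternative 1:** This plan cuts C9–C11 and C1–C10. A ketone enolate would close ring C by a 6-exo conjugate addition onto the unsaturated ester of a ring B cyclopentene, and the ester enolate formed would be allylated in the same flask, giving the B/C hydrindanone A1.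
- For it: both bond formations are standard, the cis B/C fusion follows from the intramolecular addition, and the allyl and vinyl groups of A1 are placed for a ring-closing metathesis that would put the ring A alkene at C2=C3. On precedent it is stronger than the chosen route, since no step lacks a close model.
- Against it: A1 still lacks ring A, ring D and the lactone. Its C12 is a ketone that must be reduced to the axial alcohol before it can lactonise onto C20. The quaternary C4 (methyl, vinyl, ester) has to be set on an open chain next to C5 and C6.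
- Comparison: three ring closures and several stereoselective redox steps remain after A1. The chosen route offers in exchange the closure of rings B and C, all carbons of ring D and the lactone in its final oxidation state in one step.

**Alternative 2:** This plan cuts C13–C16 and C12–O in the sense of a rearrangement. Ionisation of a C13 sulfonate in a bicyclo[2.2.2]octane isomer would shift C16 from C12 to C13, and the C20 tert-butyl ester would capture the cation at C12, giving A2.
- For it: the shift relieves strain and is stereospecific, and the lactone forms in the same event. A2 is two deprotections from the target and is the same compound as 37 of the present route. On the endgame this alternative is clearly stronger: the chosen route needs eight steps after its key step.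
- Against it: the full pentacyclic framework, with nine stereocentres, the exocyclic alkene and a correctly oriented leaving group, must exist before the key step. The migrating carbon is vinylic, so alkene participation and elimination compete with capture by the ester.
- Comparison: the difficulty is moved into the synthesis of the rearrangement substrate. The chosen route creates most of the complexity in a single early event from a simpler precursor.

**Alternative 3:** This plan cuts C4–C5 and C9–C10. One-electron oxidation of a β-keto ester would give a C4 radical that adds 6-endo to C5 of a C5=C10 alkene; the tertiary C10 radical would then add 5-exo to C9 of a ring C enone, giving the tricyclic diketone A3.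
- For it: rings A and B and four stereocentres, two of them the quaternary C4 and C10, arise in one step of a known radical cascade, and either C4 epimer of the substrate can be used. In setting C4 and C10 together it is stronger than the chosen route, which spends many steps on ring A.
- Against it: A3 carries C20 as a protected CH2OH that must be oxidised, has no oxygen at C2, has ketones at C3 and C12 that each need a stereoselective reduction, and still lacks ring D. The ring fusion depends on the transition state of the second cyclisation, and the α-keto radical must be terminated cleanly.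
- Comparison: the chosen route delivers rings B, C and D with the lactone and the C12 oxygen already in place, so that what follows is functional-group change only.

Key step: step 20

Assumptions (remarks on the chemistry):
- C9 (the chlorine-bearing carbon) is carried from 9 to 28 as a mixture of epimers; structures show the (R)-epimer. Both give the same cation 29.
- In step 2 the catalyst enantiomer that gives (R)-5 is used; which antipode that is has to be checked on 5.
- 28 is a set of cyclopentadiene tautomers that interconvert by 1,5-hydrogen shifts; the reacting 1-substituted tautomer is drawn.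
- The C11 carbinol in 31 and 32 is drawn as the epimer expected from hydride attack on the lactone face; the centre is removed in step 23.
- (S)-2-(Cyclopent-2-en-1-yl)acetic acid 13 is taken as a commercial single enantiomer.

## Route

Step 1
Reactants: 1 bromoacetyl bromide; 2 2-(trimethylsilyl)ethanol
Product: 3 2-(trimethylsilyl)ethyl bromoacetate
Conditions: pyridine, CH2Cl2, 0 °C
Reagents that add atoms: none
Why: Acylation of the alcohol by the acid bromide; pyridine binds HBr.

Step 2
Reactants: 4 tert-butyl 2-oxocyclohexane-1-carboxylate; 3 2-(trimethylsilyl)ethyl bromoacetate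
Product: 5 tert-butyl (1R)-2-oxo-1-{2-oxo-2-[2-(trimethylsilyl)ethoxy]ethyl}cyclohexane-1-carboxylate
Conditions: chiral binaphthyl N-spiro quaternary ammonium bromide (1 mol %), Cs2CO3, toluene, −30 °C
Reagents that add atoms: none
Why: Asymmetric phase-transfer alkylation of the β-keto ester enolate: the chiral ammonium ion pairs with the enolate and leaves one face open to the bromoacetate, which sets quaternary C10 as (R).

Step 3
Reactants: 5 keto diester
Product: 6 tert-butyl (1R)-1-{2-oxo-2-[2-(trimethylsilyl)ethoxy]ethyl}-2-[(trifluoromethylsulfonyl)oxy]cyclohex-2-ene-1-carboxylate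
Conditions: sodium bis(trimethylsilyl)amide, PhNTf2, THF, −78 °C
Reagents that add atoms: N-phenyl-bis(trifluoromethanesulfonimide), O=S(=O)(N(c1ccccc1)S(=O)(=O)C(F)(F)F)C(F)(F)F
Why: The ketone can enolise only toward C4 because C10 is quaternary; the sodium enolate is O-sulfonylated to the enol triflate.

Step 4
Reactants: 6 enol triflate
Product: 7 tert-butyl (1R)-1-{2-oxo-2-[2-(trimethylsilyl)ethoxy]ethyl}cyclohex-2-ene-1-carboxylate
Conditions: Pd(OAc)2 (5 mol %), PPh3, Bu3N, HCO2H, DMF, 60 °C
Reagents that add atoms: none
Why: Palladium-catalysed formate reduction of the enol triflate (oxidative addition, formate exchange, loss of CO2, reductive elimination) gives the C4=C5 alkene without touching C10.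

Step 5
Reactants: 7 cyclohexene diester
Product: 9 tert-butyl (1R)-1-{(1R)-1-chloro-2-oxo-2-[2-(trimethylsilyl)ethoxy]ethyl}cyclohex-2-ene-1-carboxylate, via lithium ester enolate 8 (not isolated)
Conditions: lithium diisopropylamide, THF, −78 °C; then N-chlorosuccinimide, −78 → 0 °C
Reagents that add atoms: N-chlorosuccinimide, O=C1CCC(=O)N1Cl
Why: C9 is the only enolisable carbon (C10 is quaternary and the tert-butyl ester has no α-hydrogen), so enolate 8 forms cleanly and is chlorinated by the N-chloro imide; both C9 epimers are carried on.

Step 6
Reactants: 9 chloro diester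
Product: 10 tert-butyl (1R)-1-{(1R)-1-chloro-2-oxo-2-[2-(trimethylsilyl)ethoxy]ethyl}-4-oxocyclohex-2-ene-1-carboxylate
Conditions: Rh2(cap)4 (1 mol %), t-BuOOH, K2CO3, CH2Cl2, 25 °C
Reagents that add atoms: tert-butyl hydroperoxide, CC(C)(C)OO
Why: Allylic oxidation by a tert-butylperoxy radical chain: C3 is the only allylic CH2 because C10 is quaternary, and the allyl radical is trapped at the unhindered C3 end, so the carbonyl is conjugated to C4=C5.

Step 7
Reactants: 10 enone
Product: 11 tert-butyl (1R)-1-{(1R)-1-chloro-2-oxo-2-[2-(trimethylsilyl)ethoxy]ethyl}-3-iodo-4-oxocyclohex-2-ene-1-carboxylate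
Conditions: I2, pyridine, CH2Cl2, 25 °C
Reagents that add atoms: iodine, II
Why: α-Iodination of the enone by addition–elimination (pyridine adds at C5, the enolate is iodinated at C4, pyridine is lost), a Baylis–Hillman-type sequence.

Step 8
Reactants: 11 iodo enone
Product: 12 1-tert-butyl 3-methyl (1R)-1-{(1R)-1-chloro-2-oxo-2-[2-(trimethylsilyl)ethoxy]ethyl}-4-oxocyclohex-2-ene-1,3-dicarboxylate
Conditions: PdCl2(PPh3)2 (5 mol %), CO (1 atm), MeOH, Et3N, DMF, 50 °C
Reagents that add atoms: carbon monoxide, [C-]#[O+]; methanol, CO
Why: Palladium-catalysed alkoxycarbonylation: oxidative addition into the C4–I bond, CO insertion and methanolysis give the alkylidene β-keto ester; with C10 quaternary the product cannot tautomerise to a dienol.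

Step 9
Reactants: 13 (S)-2-(cyclopent-2-en-1-yl)acetic acid
Product: 14 (1R,5S,8R)-8-bromo-2-oxabicyclo[3.3.0]octan-3-one
Conditions: N-bromosuccinimide, THF, 0 → 25 °C
Reagents that add atoms: N-bromosuccinimide, O=C1CCC(=O)N1Br
Why: Bromolactonisation: the carboxyl group reaches the alkene only on its own face, so the γ-lactone is cis-fused and bromine ends up trans to the ring oxygen; the (S) centre of 13 fixes all three centres.

Step 10
Reactants: 12 alkylidene keto ester; 14 bromolactone
Product: 17 ring A keto ester carrying the bromolactone at C6 (C4 methylated), via lithium lactone enolate 15 (not isolated), via lithium keto ester enolate 16 (not isolated)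
Conditions: 14, lithium diisopropylamide, THF, −78 °C; add 12, −78 °C; then MeI, DMPU, −78 → 0 °C
Reagents that add atoms: iodomethane, CI
Why: Tandem Michael addition–alkylation: enolate 15 reacts through its convex face (sets C6) at C5 of the doubly activated alkene, from the side opposite the branched chloroacetate arm on C10 and cis to the flat tert-butyl ester (sets C5). The chelated enolate 16 is then C-methylated anti to the new C5 substituent, which puts the methyl group trans and the methyl ester cis to C6 at quaternary C4.

Step 11
Reactants: 17 ring A ketone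
Product: 18 C2=C3 enol triflate of 17
Conditions: Tf2O, 2,6-di-tert-butyl-4-methylpyridine, CH2Cl2, 0 → 25 °C
Reagents that add atoms: trifluoromethanesulfonic anhydride, O=S(=O)(OS(=O)(=O)C(F)(F)F)C(F)(F)F
Why: Triflation of the ketone oxygen and loss of a proton from C2, the only enolisable position because C4 is quaternary; no strong base is used, so lactone, bromide and chloro ester are spared.

Step 12
Reactants: 18 enol triflate
Product: 19 ring A cyclohexene (C2=C3)
Conditions: Pd(OAc)2 (5 mol %), PPh3, Bu3N, HCO2H, DMF, 60 °C
Reagents that add atoms: none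
Why: Palladium-catalysed formate reduction of the enol triflate leaves the C2=C3 alkene; the secondary alkyl bromide does not add to zerovalent palladium under these conditions.

Step 13
Reactants: 19 cyclohexene
Product: 20 2β,3β-diol
Conditions: OsO4 (2 mol %), NMO, acetone/H2O, 25 °C
Reagents that add atoms: N-methylmorpholine N-oxide, C[N+]1([O-])CCOCC1; water, O
Why: Catalytic syn-dihydroxylation: with the C6 substituent equatorial the C19 and C20 esters are axial on the α-face, so osmylation should take place on the β-face and set C2 and C3 together; the bromolactone carries no alkene at this stage.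

Step 14
Reactants: 20 diol
Product: 21 2,3-acetonide
Conditions: 2,2-dimethoxypropane, pyridinium p-toluenesulfonate, acetone, 25 °C
Reagents that add atoms: 2,2-dimethoxypropane, COC(C)(C)OC
Why: Acid-catalysed transketalisation; the cis-diol closes the five-membered acetonide.

Step 15
Reactants: 21 bromolactone acetonide
Product: 22 allylic lactone (2-oxabicyclo[3.3.0]oct-7-en-3-one unit at C6)
Conditions: DBU, toluene, 90 °C
Reagents that add atoms: none
Why: E2 dehydrobromination: only a hydrogen of the ring CH2 is anti to bromine (the hydrogen on the oxygen-bearing carbon is syn), so the alkene forms next to the lactone oxygen and the lactone becomes an allylic ester.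

Step 16
Reactants: 22 silylethyl ester
Product: 23 C11 carboxylic acid
Conditions: Bu4NF, THF, 0 → 25 °C; aq. KHSO4 work-up
Reagents that add atoms: none
Why: Fluoride attacks silicon and the ester fragments by β-elimination to carboxylate, ethene and fluorotrimethylsilane; methyl and tert-butyl esters, lactone, acetonide and chloride are not touched.

Step 17
Reactants: 23 C11 acid
Product: 25 C11 diazoketone, via mixed anhydride 24 (not isolated)
Conditions: i-BuOCOCl, N-methylmorpholine, THF, −15 °C; then CH2N2, Et2O, 0 °C
Reagents that add atoms: diazomethane, C=[N+]=[N-]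
Why: First stage of the Arndt–Eistert sequence: the mixed anhydride acylates diazomethane at the more electrophilic acyl carbon to give the α-diazo ketone, which adds C12.

Step 18
Reactants: 25 diazoketone
Product: 26 chloro keto spiro-δ-lactone carrying the allylic lactone at C6
Conditions: HBF4·OEt2 (20 mol %), CH2Cl2, −40 → 0 °C
Reagents that add atoms: none
Why: Acid-promoted diazoketone cyclisation: protonation at the diazo carbon gives an α-keto diazonium ion, the carbonyl oxygen of the neighbouring C20 tert-butyl ester displaces N2 through a six-membered transition state, and the tert-butyl cation leaves as isobutene, which regenerates the acid and closes the C20–O–C12 lactone.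

Step 19
Reactants: 26 chloro keto lactone
Product: 28 chloro keto lactone bearing the cyclopentadienyl group on C6 (C7 methyl ester), via cyclopentadienyl acid 27 (not isolated)
Conditions: Pd(PPh3)4 (5 mol %), THF, 40 °C; then Me3SiCHN2, MeOH, 0 °C
Reagents that add atoms: trimethylsilyldiazomethane, C[Si](C)(C)C=[N+]=[N-]
Why: Tsuji–Trost-type elimination: zerovalent palladium ionises the allylic lactone to a π-allyl complex that carries its own carboxylate, β-hydride elimination releases the cyclopentadiene and the C7 acid, and trimethylsilyldiazomethane esterifies the acid in the same flask. No base is present, so C6 should keep its configuration.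

Step 20
Reactants: 28 chloro ketone with tethered cyclopentadiene
Product: 30 pentacyclic lactone (C11 ketone, C15=C16 alkene), via oxyallyl cation 29 (not isolated)
Conditions: Et3N (3 equiv), CF3CH2OH, 0 → 25 °C, 0.005 M
Reagents that add atoms: none
Why: Proposed new method: triethylamine in trifluoroethanol enolises the C11 ketone toward the acyloxy-bearing C12 and the enolate expels chloride from C9, giving oxyallyl cation 29 held U-shaped inside the δ-lactone; the cation then bonds through C9 and C12 to the diene termini C8 and C13, in one step or through a short-lived allyl cation/enolate pair. The closest known reaction type is the intramolecular (4+3) cycloaddition of cyclic oxyallyl cations, made from α-chloro ketones under these conditions, with tethered dienes; a cation whose ring is a lactone and whose terminus carries the ring oxygen has not been used this way. Ring B closes 5-exo through C8–C9 across the three-atom tether C10–C5–C6, and ring C closes through C12–C13 as the 6-(enolendo)-exo half of the seven-membered ring that C14 bridges. C9 is set by the cation face that the tether can reach, which C10 and C5 fix; C12 follows because the lactone ring forces both termini to bond on the same face; C8 and C13 follow from suprafacial bonding to the diene. The step needs the compact arrangement (C11–O over C15–C16, lactone over C14); the short tether should secure it, because only then can C6 span from C8 to C10 without strain while ring A points away from the diene. It also needs cycloaddition to outrun solvolysis: the C12 oxygen stabilises the cation and high dilution suppresses intermolecular capture. The 2-substituted diene tautomer cannot reach the cation and is fed back by 1,5-hydrogen shifts.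

Step 21
Reactants: 30 C11 ketone
Product: 31 C11 alcohol
Conditions: NaBH4, CeCl3·7H2O, MeOH/THF, −78 °C
Reagents that add atoms: none
Why: Luche reduction: the bridged C11 ketone cannot enolise (Bredt's rule) and is reduced at low temperature; the configuration of the carbinol is of no consequence.

Step 22
Reactants: 31 C11 alcohol
Product: 32 C11 O-phenyl thionocarbonate
Conditions: PhOC(S)Cl, pyridine, 4-(dimethylamino)pyridine (cat.), CH2Cl2, 25 °C
Reagents that add atoms: O-phenyl chlorothionoformate, S=C(Cl)Oc1ccccc1
Why: O-Acylation of the secondary alcohol to the thionocarbonate needed for radical deoxygenation.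

Step 23
Reactants: 32 thionocarbonate
Product: 33 C11-deoxy pentacycle (C15=C16 alkene)
Conditions: Bu3SnH, AIBN (cat.), toluene, 90 °C
Reagents that add atoms: none
Why: Barton–McCombie deoxygenation: the C11 radical is reduced by the stannane faster than it can shift the neighbouring acyloxy group, and it cannot reach C15=C16 in a ring of useful size.

Step 24
Reactants: 33 alkene
Product: 35 C16 alcohol, via alkylborane 34 (not isolated)
Conditions: 9-BBN, THF, 0 → 25 °C; then H2O2, aq. NaHCO3, 0 °C
Reagents that add atoms: hydrogen peroxide, OO
Why: Hydroboration–oxidation: boron should add to C16, away from quaternary C8, on the exo face of the strained alkene (the C14 side); buffered peroxide spares lactone and esters. The C16 configuration is lost in step 25.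

Step 25
Reactants: 35 C16 alcohol
Product: 36 C16 ketone
Conditions: DMP (1,1,1-triacetoxy-1,1-dihydro-1,2-benziodoxol-3(1H)-one), CH2Cl2, 25 °C
Reagents that add atoms: none
Why: Dess–Martin oxidation of the secondary alcohol under neutral conditions.

Step 26
Reactants: 36 C16 ketone
Product: 37 2,3-acetonide 7,19-dimethyl ester of the target
Conditions: Ph3PCH3Br, KOt-Bu, THF, 0 → 25 °C
Reagents that add atoms: methyltriphenylphosphonium bromide, C[P+](c1ccccc1)(c1ccccc1)c1ccccc1.[Br-]
Why: Wittig methylenation of the cyclopentanone; the ylide at 0 °C tolerates the esters and the lactone and is too weak a base to disturb C6.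

Step 27
Reactants: 37 acetonide
Product: 38 7,19-dimethyl ester of the target
Conditions: AcOH/H2O (4:1), 40 °C
Reagents that add atoms: none
Why: Acid-catalysed hydrolysis of the acetonide under conditions mild enough for the exocyclic alkene.

Step 28
Reactants: 38 diol dimethyl ester
Product: 39 CNP0212122.1 (target diacid)
Conditions: n-PrSLi (from n-PrSH and n-BuLi), HMPA, 25 °C; then aq. HCl
Reagents that add atoms: none
Why: SN2 demethylation: the thiolate attacks the O-methyl carbons of the hindered C7 and C19 esters, while the lactone is spared because the backside of C12 is blocked by the cage; acidification gives the diacid.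

## Compound list

1 | bromoacetyl bromide | BrCC(Br)=O | starting material
2 | 2-(trimethylsilyl)ethanol | C[Si](C)(C)CCO | starting material
3 | 2-(trimethylsilyl)ethyl bromoacetate | C[Si](C)(C)CCOC(=O)CBr | intermediate
4 | tert-butyl 2-oxocyclohexane-1-carboxylate | CC(C)(C)OC(=O)C1CCCCC1=O | starting material
5 | tert-butyl (1R)-2-oxo-1-{2-oxo-2-[2-(trimethylsilyl)ethoxy]ethyl}cyclohexane-1-carboxylate | C[Si](C)(C)CCOC(=O)C[C@@]2(CCCCC2=O)C(=O)OC(C)(C)C | intermediate
6 | enol triflate of 5 (C4=C5, triflate on C5) | C[Si](C)(C)CCOC(=O)C[C@@]2(CCCC=C2OS(=O)(=O)C(F)(F)F)C(=O)OC(C)(C)C | intermediate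
7 | tert-butyl (1R)-1-{2-oxo-2-[2-(trimethylsilyl)ethoxy]ethyl}cyclohex-2-ene-1-carboxylate | C[Si](C)(C)CCOC(=O)C[C@@]2(CCCC=C2)C(=O)OC(C)(C)C | intermediate
8 | lithium enolate of 7 (C9=C11) | C[Si](C)(C)CCOC(O[Li])=C[C@@]2(CCCC=C2)C(=O)OC(C)(C)C | intermediate
9 | tert-butyl (1R)-1-{(1R)-1-chloro-2-oxo-2-[2-(trimethylsilyl)ethoxy]ethyl}cyclohex-2-ene-1-carboxylate | C[Si](C)(C)CCOC(=O)[C@H](Cl)[C@@]2(CCCC=C2)C(=O)OC(C)(C)C | intermediate
10 | 4-oxo derivative of 9 (C3 ketone, C4=C5) | C[Si](C)(C)CCOC(=O)[C@H](Cl)[C@@]2(CCC(=O)C=C2)C(=O)OC(C)(C)C | intermediate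
11 | 3-iodo-4-oxo derivative (iodine on C4) | C[Si](C)(C)CCOC(=O)[C@H](Cl)[C@@]2(CCC(=O)C(I)=C2)C(=O)OC(C)(C)C | intermediate
12 | 1-tert-butyl 3-methyl (1R)-1-{(1R)-1-chloro-2-oxo-2-[2-(trimethylsilyl)ethoxy]ethyl}-4-oxocyclohex-2-ene-1,3-dicarboxylate | C[Si](C)(C)CCOC(=O)[C@H](Cl)[C@@]2(CCC(=O)C(C(=O)OC)=C2)C(=O)OC(C)(C)C | intermediate
13 | (S)-2-(cyclopent-2-en-1-yl)acetic acid | OC(=O)C[C@H]1C=CCC1 | starting material
14 | (1R,5S,8R)-8-bromo-2-oxabicyclo[3.3.0]octan-3-one | C1C(=O)O[C@H]2[C@H](Br)CC[C@@H]12 | intermediate
15 | lithium enolate of 14 | C1=C(O[Li])O[C@H]2[C@H](Br)CC[C@@H]12 | intermediate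
16 | lithium enolate of the Michael adduct (C3–O–Li, C3=C4) | C[Si](C)(C)CCOC(=O)[C@H](Cl)[C@@]2(CCC(O[Li])=C(C(=O)OC)[C@H]2[C@@H]5C(=O)O[C@H]6[C@H](Br)CC[C@@H]56)C(=O)OC(C)(C)C | intermediate
17 | ring A ketone: C3=O, C4 (CH3, CO2Me), C5 bearing the bromolactone through C6, C10 (CO2t-Bu, chloro silylethyl acetate arm) | C[Si](C)(C)CCOC(=O)[C@H](Cl)[C@@]2(CCC(=O)[C@@](C)(C(=O)OC)[C@H]2[C@@H]5C(=O)O[C@H]6[C@H](Br)CC[C@@H]56)C(=O)OC(C)(C)C | intermediate
18 | enol triflate of 17 (C2=C3, triflate on C3) | C[Si](C)(C)CCOC(=O)[C@H](Cl)[C@@]2(CC=C(OS(=O)(=O)C(F)(F)F)[C@@](C)(C(=O)OC)[C@H]2[C@@H]5C(=O)O[C@H]6[C@H](Br)CC[C@@H]56)C(=O)OC(C)(C)C | intermediate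
19 | ring A cyclohexene (C2=C3) | C[Si](C)(C)CCOC(=O)[C@H](Cl)[C@@]2(CC=C[C@@](C)(C(=O)OC)[C@H]2[C@@H]5C(=O)O[C@H]6[C@H](Br)CC[C@@H]56)C(=O)OC(C)(C)C | intermediate
20 | 2β,3β-diol | C[Si](C)(C)CCOC(=O)[C@H](Cl)[C@@]2(C[C@H](O)[C@H](O)[C@@](C)(C(=O)OC)[C@H]2[C@@H]5C(=O)O[C@H]6[C@H](Br)CC[C@@H]56)C(=O)OC(C)(C)C | intermediate
21 | 2,3-acetonide of 20 | C[Si](C)(C)CCOC(=O)[C@H](Cl)[C@@]2(C[C@@H]4OC(C)(C)O[C@@H]4[C@@](C)(C(=O)OC)[C@H]2[C@@H]5C(=O)O[C@H]6[C@H](Br)CC[C@@H]56)C(=O)OC(C)(C)C | intermediate
22 | allylic lactone (2-oxabicyclo[3.3.0]oct-7-en-3-one at C6) | C[Si](C)(C)CCOC(=O)[C@H](Cl)[C@@]2(C[C@@H]4OC(C)(C)O[C@@H]4[C@@](C)(C(=O)OC)[C@H]2[C@@H]5C(=O)O[C@H]6C=CC[C@@H]56)C(=O)OC(C)(C)C | intermediate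
23 | C11 carboxylic acid | OC(=O)[C@H](Cl)[C@@]2(C[C@@H]4OC(C)(C)O[C@@H]4[C@@](C)(C(=O)OC)[C@H]2[C@@H]5C(=O)O[C@H]6C=CC[C@@H]56)C(=O)OC(C)(C)C | intermediate
24 | mixed isobutyl carbonic anhydride of 23 | CC(C)COC(=O)OC(=O)[C@H](Cl)[C@@]2(C[C@@H]4OC(C)(C)O[C@@H]4[C@@](C)(C(=O)OC)[C@H]2[C@@H]5C(=O)O[C@H]6C=CC[C@@H]56)C(=O)OC(C)(C)C | intermediate
25 | C11 diazoketone (C12 = CHN2) | [N-]=[N+]=CC(=O)[C@H](Cl)[C@@]2(C[C@@H]4OC(C)(C)O[C@@H]4[C@@](C)(C(=O)OC)[C@H]2[C@@H]5C(=O)O[C@H]6C=CC[C@@H]56)C(=O)OC(C)(C)C | intermediate
26 | chloro keto spiro-δ-lactone with the allylic lactone at C6 | C1C(=O)[C@H](Cl)[C@@]2(C[C@@H]4OC(C)(C)O[C@@H]4[C@@](C)(C(=O)OC)[C@H]2[C@@H]5C(=O)O[C@H]6C=CC[C@@H]56)C(=O)O1 | intermediate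
27 | C7 acid with cyclopentadienyl group on C6 | C1C(=O)[C@H](Cl)[C@@]2(C[C@@H]4OC(C)(C)O[C@@H]4[C@@](C)(C(=O)OC)[C@H]2[C@H](C(=O)O)C3=CC=CC3)C(=O)O1 | intermediate
28 | key-step precursor: ring A spiro-lactone chloro ketone, cyclopentadienyl and CO2Me on C6 | C1C(=O)[C@H](Cl)[C@@]2(C[C@@H]4OC(C)(C)O[C@@H]4[C@@](C)(C(=O)OC)[C@H]2[C@H](C(=O)OC)C3=CC=CC3)C(=O)O1 | intermediate
29 | lactone-embedded oxyallyl cation (C9–C11–C12) | [CH+]1C([O-])=C[C@@]2(C[C@@H]4OC(C)(C)O[C@@H]4[C@@](C)(C(=O)OC)[C@H]2[C@H](C(=O)OC)C3=CC=CC3)C(=O)O1 | intermediate
30 | pentacyclic lactone, C11 ketone, C15=C16 alkene | C1=C[C@]23C[C@H]1[C@@H]1C(=O)[C@H]2[C@@]2(C[C@@H]4OC(C)(C)O[C@@H]4[C@@](C)(C(=O)OC)[C@H]2[C@@H]3C(=O)OC)C(=O)O1 | intermediate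
31 | C11 alcohol | C1=C[C@]23C[C@H]1[C@@H]1[C@H](O)[C@H]2[C@@]2(C[C@@H]4OC(C)(C)O[C@@H]4[C@@](C)(C(=O)OC)[C@H]2[C@@H]3C(=O)OC)C(=O)O1 | intermediate
32 | C11 O-phenyl thionocarbonate | C1=C[C@]23C[C@H]1[C@@H]1[C@H](OC(=S)Oc5ccccc5)[C@H]2[C@@]2(C[C@@H]4OC(C)(C)O[C@@H]4[C@@](C)(C(=O)OC)[C@H]2[C@@H]3C(=O)OC)C(=O)O1 | intermediate
33 | C11-deoxy pentacycle, C15=C16 alkene | C1=C[C@]23C[C@H]1[C@@H]1C[C@H]2[C@@]2(C[C@@H]4OC(C)(C)O[C@@H]4[C@@](C)(C(=O)OC)[C@H]2[C@@H]3C(=O)OC)C(=O)O1 | intermediate
34 | C16 B-alkyl-9-borabicyclo[3.3.1]nonane | C5CCC6CCCC5B6[C@@H]1C[C@]23C[C@H]1[C@@H]1C[C@H]2[C@@]2(C[C@@H]4OC(C)(C)O[C@@H]4[C@@](C)(C(=O)OC)[C@H]2[C@@H]3C(=O)OC)C(=O)O1 | intermediate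
35 | C16 alcohol (exo) | O[C@@H]1C[C@]23C[C@H]1[C@@H]1C[C@H]2[C@@]2(C[C@@H]4OC(C)(C)O[C@@H]4[C@@](C)(C(=O)OC)[C@H]2[C@@H]3C(=O)OC)C(=O)O1 | intermediate
36 | C16 ketone | O=C1C[C@]23C[C@H]1[C@@H]1C[C@H]2[C@@]2(C[C@@H]4OC(C)(C)O[C@@H]4[C@@](C)(C(=O)OC)[C@H]2[C@@H]3C(=O)OC)C(=O)O1 | intermediate
37 | 2,3-acetonide 7,19-dimethyl ester of the target | C=C1C[C@]23C[C@H]1[C@@H]1C[C@H]2[C@@]2(C[C@@H]4OC(C)(C)O[C@@H]4[C@@](C)(C(=O)OC)[C@H]2[C@@H]3C(=O)OC)C(=O)O1 | intermediate
38 | 7,19-dimethyl ester of the target | C=C1C[C@]23C[C@H]1[C@@H]1C[C@H]2[C@@]2(C[C@H](O)[C@H](O)[C@@](C)(C(=O)OC)[C@H]2[C@@H]3C(=O)OC)C(=O)O1 | intermediate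
39 | CNP0212122.1 | C=C1C[C@]23C[C@H]1[C@@H]1C[C@H]2[C@@]2(C[C@H](O)[C@H](O)[C@@](C)(C(=O)O)[C@H]2[C@@H]3C(=O)O)C(=O)O1 | target

## Step count and least certain steps

Total: 28 steps. Longest linear sequence: 27 steps (steps 1–8 and 10–28); step 9 is a one-step branch.

**Step 20 (key step).** The cation 29 may be captured by trifluoroethanol or collapse by other ionic pathways faster than it cyclises. The base may also move the diene into conjugation with the C7 ester or epimerise C6, and the extended approach would give the lactone on the wrong side of ring C.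

**Step 10.** The most likely failure is poor facial selectivity at C5, because the two C10 substituents differ in shape more than in size; 1,2-addition or proton transfer to the enolate may also compete. The fallback moves the control from the substrate to a chiral Lewis acid. It sets out from 14, which is converted (t-BuMe2SiOTf, Et3N) into the silyl ketene acetal F1. A Mukaiyama–Michael addition of F1 to 12, catalysed by Cu(OTf)2 with a chiral bis(oxazoline) ligand chosen to match the wanted face, gives the β-keto ester F2. Methylation of F2 (K2CO3, MeI, acetone) rejoins the route at 17.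

**Step 19.** Oxidative addition of zerovalent palladium into the C9–Cl bond next to the ketone may compete with ionisation of the allylic lactone. The fallback masks the ketone during the palladium step. It sets out from 26: Luche reduction gives the chlorohydrin lactone F3, the palladium elimination and esterification then give the cyclopentadienyl chlorohydrin F4, and Dess–Martin oxidation of F4 rejoins the route at 28.

**Step 2.** The ion-pair alkylation may discriminate the enolate faces insufficiently with a bromoacetate electrophile. The fallback builds the same centre by a Tsuji–Trost asymmetric allylation. It sets out from 4: allyl acetate, a zerovalent palladium source and a chiral diamine-derived bisphosphine give the allyl keto ester F5. Oxidative cleavage of the alkene (RuCl3, NaIO4) gives the acid F6, and esterification of F6 with 2 (carbodiimide, 4-(dimethylamino)pyridine) rejoins the route at 5.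

**Step 21 (with steps 22 and 23).** If hydride enters from the alkene side, the new C11 alkoxide lies next to C20 and the lactone acyl group may migrate to it. The fallback avoids the alcohol. It sets out from 30: ethane-1,2-dithiol with a mild Lewis acid (Zn(OTf)2) gives the C11 dithiolane F7, and radical desulfurisation of F7 with Bu3SnH and AIBN rejoins the route at 33.

## Further compounds

F1 | step 10 | tert-butyldimethylsilyl ketene acetal of 14 | C1=C(O[Si](C)(C)C(C)(C)C)O[C@H]2[C@H](Br)CC[C@@H]12
F2 | step 10 | Michael adduct β-keto ester (C4–H) | C[Si](C)(C)CCOC(=O)[C@H](Cl)[C@@]2(CCC(=O)C(C(=O)OC)[C@H]2[C@@H]5C(=O)O[C@H]6[C@H](Br)CC[C@@H]56)C(=O)OC(C)(C)C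
F3 | step 19 | C11 chlorohydrin lactone with allylic lactone | C1C(O)[C@H](Cl)[C@@]2(C[C@@H]4OC(C)(C)O[C@@H]4[C@@](C)(C(=O)OC)[C@H]2[C@@H]5C(=O)O[C@H]6C=CC[C@@H]56)C(=O)O1
F4 | step 19 | C11 chlorohydrin lactone with cyclopentadienyl group and C7 methyl ester | C1C(O)[C@H](Cl)[C@@]2(C[C@@H]4OC(C)(C)O[C@@H]4[C@@](C)(C(=O)OC)[C@H]2[C@H](C(=O)OC)C3=CC=CC3)C(=O)O1
F5 | step 2 | tert-butyl (1R)-1-allyl-2-oxocyclohexane-1-carboxylate | C=CC[C@@]2(CCCCC2=O)C(=O)OC(C)(C)C
F6 | step 2 | (1R)-[1-(tert-butoxycarbonyl)-2-oxocyclohexyl]acetic acid | OC(=O)C[C@@]2(CCCCC2=O)C(=O)OC(C)(C)C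
F7 | step 21 | C11 1,3-dithiolane of 30 | C1=C[C@]23C[C@H]1[C@@H]1C5(SCCS5)[C@H]2[C@@]2(C[C@@H]4OC(C)(C)O[C@@H]4[C@@](C)(C(=O)OC)[C@H]2[C@@H]3C(=O)OC)C(=O)O1
A1 | alternative 1 | B/C hydrindanone with C9–H and allylated quaternary C10 | C[Si](C)(C)C#CC[C@]23CCC(=O)C[C@H]2[C@@](CC=C)(C(=O)OC)[C@@H]([C@@](C)(C=C)C(=O)OC)[C@@H]3C(=O)OC
A2 | alternative 2 | 2,3-acetonide 7,19-dimethyl ester of the target (identical with 37) | C=C1C[C@]23C[C@H]1[C@@H]1C[C@H]2[C@@]2(C[C@@H]4OC(C)(C)O[C@@H]4[C@@](C)(C(=O)OC)[C@H]2[C@@H]3C(=O)OC)C(=O)O1
A3 | alternative 3 | tricyclic A/B/C diketone with C4, C5, C9 and C10 set | COC(OC)C[C@]23CCC(=O)C[C@H]2[C@@]2(CCC(=O)[C@@](C)(C(=O)OC)[C@H]2[C@@H]3C(=O)OC)CO[Si](C)(C)C(C)(C)C
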